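If a catalyst has to go round many times in a fixed time, ask how long each round may take. Starting material and reagent pass through the catalyst's working round and leave as target, while impurity takes free catalyst out of that round for good.

- east: starting material 1.4 M; reagent 2.30 M; free catalyst 46 mM; impurity 35 mM; time 80 min
- north: starting material 1.4 M; reagent 1.50 M; free catalyst 46 mM; impurity 35 mM; time 80 min

    starting material + free catalyst → catalyst intermediate A (k1 = 0.131 M⁻¹ s⁻¹)
    catalyst intermediate A → catalyst intermediate B (k2 = 0.145 s⁻¹)
    reagent + catalyst intermediate B → catalyst intermediate C (k3 = 0.0969 M⁻¹ s⁻¹)
    catalyst intermediate C → free catalyst + target (k4 = 0.763 s⁻¹)
    free catalyst + impurity → spent catalyst (k5 = 2.19 M⁻¹ s⁻¹)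

- which of these there is most of at the end, counted by the starting material in it, east (catalyst intermediate B / target / catalyst intermediate A / starting material)
- which of these there is most of at the end, counted by the starting material in it, north (catalyst intermediate B / target / catalyst intermediate A / starting material)
- amount of the one of these that there is most of at the end, in percent of the starting material charged, east
- amount of the one of these that there is most of at the end, in percent of the starting material charged, north

I take it that the impurity is consumed, one catalyst each, which leaves S = 11.0 mM in the round. Each of these must then go round 127 times, so the mean time a round may take, the round budget b = tS/c, with t the time and c the starting material charged, is 37.7 s. It is the same in east and north, for reagent does not enter it.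

The round's own time is τ = 1/(k1·a) + 1/k2 + 1/(k3·r) + 1/k4. I replace the falling curves by their means: a is half of c, and r is the reagent charge minus half of c. That gives τ = 32.0 s in north and 25.6 s in east, so both fit the budget, east with the wider margin.

Now turn the settings. Catalyst and impurity act through their difference, so they move b directly. By this reckoning, north's b falls level with its τ once S has lost 1.66 mM of its 11.0 mM. Reagent enters τ and not b, and time stretches b in proportion.

The means flatter, though: at 0.140 M of starting material the first step alone takes 54.5 s, more than b. So I commit to target leading in both flasks, with north some way short of complete and east nearer.

The forecast gives target in both, 98.6% east and 94% north, and says of north that “step 3 slows sharply near the end”.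

The flask gives target in both, 98.8% east and 94.3% north, with 5.39% of the starting material still unbound in north. Reckoned from b, north's mean round took about 40.0 s, against my 32.0 s. The neighbour of north with 0.90 M of reagent has reagent as its limiting reagent, which caps target at 64.3%. Its budget for that amount is 58.7 s, against a round of 39.2 s, so the cap should show. That neighbour reads 63.0% of target.

The numbers of this flask stand for no real mixture; what happens was integrated by code.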